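**Retrosynthetic overview**
1. Target 25 is cut at the C2′=C3′ alkene by E-selective cross-metathesis into allyl-dioxane acid 18 and (S)-vinyl carbinol 24 (five steps from dihydro-β-ionone, configuration from a Sharpless epoxidation).
2. The route rests on C6 of the 1,2-dioxane (ring O1–O2–C3–C4–C5–C6). This fully substituted carbon, bearing CH3, O1, C5 and chain carbon C1′, is read as the carbonyl carbon of 6-methylhept-5-en-2-one, and C1′ and C2′ as two ylide methylenes tied back to the C6 oxygen in an oxetane.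
3. The dioxane closes when a C3 hydroperoxide opens that oxetane at C6 with inversion (6-exo), which frees C2′ as CH2OH for one-carbon extension to the allyl group; the C3–OOH group comes from the anti C3 alcohol by sulfonate displacement, also with inversion.
4. C3 and Cα (C2 of the propanoic acid) come from the prenyl terminus by SeO2 oxidation and asymmetric hydroboration; the allylic CH2OH made there ends as CO2H.
5. Ring order: transient oxirane, then temporary oxetane (both in step 1), then the 1,2-dioxane (step 7); the cyclohexene ring is bought with dihydro-β-ionone.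

Key step: step 1

Remark: the antipode of binaphthol (step 1) and of IpcBH2 (step 4) is assigned by analogy with simple alkyl methyl ketones and trisubstituted alkenes; if the sense of induction proves opposite, the other antipode, equally available, is used.

**Step 1**
Reactants: 1 6-methylhept-5-en-2-one; 2 trimethylsulfoxonium chloride
Product: 5 (2R)-2-methyl-2-(4-methylpent-3-en-1-yl)oxetane, via dimethylsulfoxonium methylide 3 (not isolated), via oxirane 4 (not isolated)
Conditions: 2, NaH, THF, reflux, filter (salt-free solution of 3); 1, 3 (1.2 equiv), LaLi3((R)-binaphthoxide)3 (5 mol%, from La(OiPr)3, (R)-binaphthol, nBuLi), (2,4,6-(MeO)3C6H2)3P=O (5 mol%), 5 Å MS, THF, rt; then 3 (1.2 equiv), more catalyst (to 20 mol%), 45 °C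
Reagents that add atoms: none
Why: The ylide adds to the ketone bound to the lanthanum–lithium binaphthoxide (the phosphine oxide on lanthanum tightens the chiral pocket) and the betaine closes 3-exo-tet with loss of DMSO to oxirane 4; a second ylide then opens 4 at its CH2 and the alkoxide expels DMSO 4-exo-tet to give oxetane 5. This is the known one-pot catalytic asymmetric Corey–Chaykovsky epoxidation of a methyl ketone followed by ylide ring expansion to a 2,2-disubstituted oxetane. The new centre (C6 of the target) is set in the first methylene transfer by enantioface selection between CH3 and the homoprenyl chain on the catalyst, and it is not touched in the second transfer, which only forms the C1′–C2′ and O–C2′ bonds. Because the same catalyst should expand the major enantiomer of 4 faster, the second transfer should raise the enantiomeric purity of 5 above that of 4. The step needs chemoselectivity for C=O over the trisubstituted alkene and for the CH2 over the quaternary carbon of 4; the stabilised sulfoxonium ylide attacks only the carbonyl and the unhindered oxirane carbon, so the prenyl terminus should pass unchanged.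

**Step 2**
Reactants: 5 (2R)-2-methyl-2-(4-methylpent-3-en-1-yl)oxetane
Product: 7 (2E)-2-methyl-5-[(2R)-2-methyloxetan-2-yl]pent-2-en-1-ol, via enal 6 (not isolated)
Conditions: SeO2 (0.3 equiv), tBuOOH, CH2Cl2, 0 °C → rt; then NaBH4, MeOH, 0 °C
Reagents that add atoms: selenium dioxide O=[Se]=O (oxygen carrier); tert-butyl hydroperoxide CC(C)(C)OO (terminal oxidant)
Why: SeO2 allylic oxidation (ene reaction, then [2,3]-sigmatropic shift) is selective for the (E)-methyl of a prenyl-type alkene, the over-oxidised enal 6 is returned to the alcohol by NaBH4, and the oxetane should tolerate these weakly acidic conditions.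

**Step 3**
Reactants: 7 (2E)-2-methyl-5-[(2R)-2-methyloxetan-2-yl]pent-2-en-1-ol
Product: 8 tert-butyl(dimethyl){[(2E)-2-methyl-5-[(2R)-2-methyloxetan-2-yl]pent-2-en-1-yl]oxy}silane
Conditions: TBSCl, imidazole, DMF, rt
Reagents that add atoms: tert-butyldimethylsilyl chloride CC(C)(C)[Si](C)(C)Cl
Why: Standard silylation of a primary allylic alcohol gives an ether that should survive borane, base, peroxide and mild Lewis acid and that is removed late with fluoride.

**Step 4**
Reactants: 8 tert-butyl(dimethyl){[(2E)-2-methyl-5-[(2R)-2-methyloxetan-2-yl]pent-2-en-1-yl]oxy}silane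
Product: 10 (2S,3R)-1-{[tert-butyl(dimethyl)silyl]oxy}-2-methyl-5-[(2R)-2-methyloxetan-2-yl]pentan-3-ol, via organoborane 9 (not isolated)
Conditions: IpcBH2 (from (−)-α-pinene), THF, −25 °C; then NaOH, H2O2, 0 °C → rt
Reagents that add atoms: hydrogen peroxide OO
Why: In this Brown asymmetric hydroboration boron adds to C3 (the less substituted carbon, remote from the silyloxy group) and hydrogen to Cα on the same face, chosen by the isopinocampheyl group, and oxidation with retention should give the anti (2S,3R) alcohol, any minor diastereomer being removable at the latest after ring closure in step 7.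

**Step 5**
Reactants: 10 (2S,3R)-1-{[tert-butyl(dimethyl)silyl]oxy}-2-methyl-5-[(2R)-2-methyloxetan-2-yl]pentan-3-ol
Product: 11 (2S,3R)-1-{[tert-butyl(dimethyl)silyl]oxy}-2-methyl-5-[(2R)-2-methyloxetan-2-yl]pentan-3-yl 4-nitrobenzenesulfonate
Conditions: 4-NO2C6H4SO2Cl, Et3N, DMAP (cat.), CH2Cl2, 0 °C; used at once
Reagents that add atoms: 4-nitrobenzenesulfonyl chloride O=S(=O)(Cl)c1ccc(cc1)[N+](=O)[O-]
Why: O-Sulfonylation with retention turns the C3 hydroxyl into a good leaving group under basic, non-ionising conditions that leave the oxetane and silyl ether alone.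

**Step 6**
Reactants: 11 (2S,3R)-1-{[tert-butyl(dimethyl)silyl]oxy}-2-methyl-5-[(2R)-2-methyloxetan-2-yl]pentan-3-yl 4-nitrobenzenesulfonate
Product: 12 tert-butyl({(2S,3S)-3-hydroperoxy-2-methyl-5-[(2R)-2-methyloxetan-2-yl]pentyl}oxy)dimethylsilane
Conditions: 50% aq. H2O2 (large excess), KOH, THF/MeOH, 0 °C → rt
Reagents that add atoms: hydrogen peroxide OO
Why: SN2 displacement of a secondary arenesulfonate by hydroperoxide anion, an α-effect nucleophile, should invert C3 (3R → 3S), the excess of H2O2 holds back a second alkylation to the dialkyl peroxide, and the oxetane is inert to base.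

**Step 7**
Reactants: 12 tert-butyl({(2S,3S)-3-hydroperoxy-2-methyl-5-[(2R)-2-methyloxetan-2-yl]pentyl}oxy)dimethylsilane
Product: 13 2-[(3S,6S)-6-[(2S)-1-{[tert-butyl(dimethyl)silyl]oxy}propan-2-yl]-3-methyl-1,2-dioxan-3-yl]ethan-1-ol
Conditions: Yb(OTf)3 (10 mol%), CH2Cl2, 0 °C → rt
Reagents that add atoms: none
Why: In this known Lewis-acid-mediated intramolecular opening of an oxetane by a hydroperoxide, the terminal peroxide oxygen attacks the activated tertiary carbon 6-exo-tet from the face opposite the departing oxetane oxygen, so C6 should be inverted ((R)-oxetane → (S) at the methyl-bearing ring carbon) and the former oxetane CH2O is released as the C2′ alcohol.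

**Step 8**
Reactants: 13 2-[(3S,6S)-6-[(2S)-1-{[tert-butyl(dimethyl)silyl]oxy}propan-2-yl]-3-methyl-1,2-dioxan-3-yl]ethan-1-ol
Product: 14 [(3S,6S)-6-[(2S)-1-{[tert-butyl(dimethyl)silyl]oxy}propan-2-yl]-3-methyl-1,2-dioxan-3-yl]acetaldehyde
Conditions: Dess–Martin periodinane, NaHCO3, CH2Cl2, 0 °C → rt
Reagents that add atoms: none
Why: Buffered Dess–Martin oxidation of a primary alcohol is neutral and non-reducing, so the dialkyl peroxide and the β-peroxy aldehyde formed should both survive if 14 is used directly.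

**Step 9**
Reactants: 14 [(3S,6S)-6-[(2S)-1-{[tert-butyl(dimethyl)silyl]oxy}propan-2-yl]-3-methyl-1,2-dioxan-3-yl]acetaldehyde
Product: 15 tert-butyl(dimethyl){(2S)-2-[(3S,6S)-6-methyl-6-(prop-2-en-1-yl)-1,2-dioxan-3-yl]propoxy}silane
Conditions: Ph3PCH3Br, KN(SiMe3)2, THF, 0 °C; then 14, −78 → 0 °C
Reagents that add atoms: methyltriphenylphosphonium bromide C[P+](c1ccccc1)(c1ccccc1)c1ccccc1.[Br-]
Why: Wittig methylenation of an unhindered aldehyde is fast at −78 °C, which should outrun enolisation and loss of the β-peroxy group, and it installs C3′ as the terminal carbon of the allyl group.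

**Step 10**
Reactants: 15 tert-butyl(dimethyl){(2S)-2-[(3S,6S)-6-methyl-6-(prop-2-en-1-yl)-1,2-dioxan-3-yl]propoxy}silane
Product: 16 (2S)-2-[(3S,6S)-6-methyl-6-(prop-2-en-1-yl)-1,2-dioxan-3-yl]propan-1-ol
Conditions: HF·pyridine, pyridine, THF, 0 °C → rt
Reagents that add atoms: none
Why: Buffered fluoride desilylation is not basic enough to trigger base-induced peroxide fragmentation and leaves the alkene untouched.

**Step 11**
Reactants: 16 (2S)-2-[(3S,6S)-6-methyl-6-(prop-2-en-1-yl)-1,2-dioxan-3-yl]propan-1-ol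
Product: 18 (2R)-2-[(3S,6S)-6-methyl-6-(prop-2-en-1-yl)-1,2-dioxan-3-yl]propanoic acid, via aldehyde 17 (not isolated)
Conditions: TEMPO (20 mol%), PhI(OAc)2 (2.5 equiv), MeCN/H2O (1:1), rt
Reagents that add atoms: water O
Why: Oxoammonium-mediated oxidation of a primary alcohol through the aldehyde hydrate to the acid runs at slightly acidic pH, so the α-methyl centre should not epimerise and the β-peroxide should not eliminate, and the terminal alkene is inert (the descriptor at Cα changes from S to R only because CO2H outranks C3).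

**Step 12**
Reactants: 19 dihydro-β-ionone (4-(2,6,6-trimethylcyclohex-1-en-1-yl)butan-2-one)
Product: 20 ethyl (2E)-3-methyl-5-(2,6,6-trimethylcyclohex-1-en-1-yl)pent-2-enoate
Conditions: (EtO)2P(O)CH2CO2Et, NaH, THF, 0 °C → reflux; chromatographic removal of the minor (Z)-ester
Reagents that add atoms: triethyl phosphonoacetate CCOC(=O)CP(=O)(OCC)OCC
Why: Horner–Wadsworth–Emmons olefination of a methyl ketone gives mainly the (E)-trisubstituted enoate, and the isomers are separable.

**Step 13**
Reactants: 20 ethyl (2E)-3-methyl-5-(2,6,6-trimethylcyclohex-1-en-1-yl)pent-2-enoate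
Product: 21 (2E)-3-methyl-5-(2,6,6-trimethylcyclohex-1-en-1-yl)pent-2-en-1-ol
Conditions: iBu2AlH (2.5 equiv), CH2Cl2, −78 °C
Reagents that add atoms: none
Why: 1,2-Reduction of an enoate by iBu2AlH gives the allylic alcohol without touching either alkene.

**Step 14**
Reactants: 21 (2E)-3-methyl-5-(2,6,6-trimethylcyclohex-1-en-1-yl)pent-2-en-1-ol
Product: 22 [(2S,3S)-3-methyl-3-[2-(2,6,6-trimethylcyclohex-1-en-1-yl)ethyl]oxiran-2-yl]methanol
Conditions: Ti(OiPr)4 (10 mol%), L-(+)-diethyl tartrate (12 mol%), tBuOOH, 4 Å MS, CH2Cl2, −20 °C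
Reagents that add atoms: tert-butyl hydroperoxide CC(C)(C)OO
Why: Sharpless asymmetric epoxidation of an (E)-3,3-disubstituted allylic alcohol is directed by the hydroxyl, so the ring alkene is untouched, and the L-tartrate complex should give the (2S,3S) epoxide as it does with geraniol, which fixes the future carbinol carbon.

**Step 15**
Reactants: 22 [(2S,3S)-3-methyl-3-[2-(2,6,6-trimethylcyclohex-1-en-1-yl)ethyl]oxiran-2-yl]methanol
Product: 23 (2R,3S)-2-(iodomethyl)-3-methyl-3-[2-(2,6,6-trimethylcyclohex-1-en-1-yl)ethyl]oxirane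
Conditions: PPh3, I2, imidazole, CH2Cl2, 0 °C
Reagents that add atoms: iodine II
Why: Appel-type iodination of the primary alcohol leaves the epoxide and both stereocentres untouched (the C2 descriptor changes only because CH2I outranks C3).

**Step 16**
Reactants: 23 (2R,3S)-2-(iodomethyl)-3-methyl-3-[2-(2,6,6-trimethylcyclohex-1-en-1-yl)ethyl]oxirane
Product: 24 (3S)-3-methyl-5-(2,6,6-trimethylcyclohex-1-en-1-yl)pent-1-en-3-ol
Conditions: Zn dust, EtOH, reflux
Reagents that add atoms: none
Why: Zinc insertion into the C–I bond and β-elimination of the epoxide oxygen (reductive epoxide opening) gives the tertiary allylic alcohol with the C3–O bond intact, so the (S) configuration set in step 14 is retained.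

**Step 17**
Reactants: 18 (2R)-2-[(3S,6S)-6-methyl-6-(prop-2-en-1-yl)-1,2-dioxan-3-yl]propanoic acid; 24 (3S)-3-methyl-5-(2,6,6-trimethylcyclohex-1-en-1-yl)pent-1-en-3-ol (3 equiv)
Product: 25 (2R)-2-[(3S,6S)-6-[(2E,4S)-4-hydroxy-4-methyl-6-(2,6,6-trimethylcyclohex-1-en-1-yl)hex-2-en-1-yl]-6-methyl-1,2-dioxan-3-yl]propanoic acid (CNP0195960.3)
Conditions: second-generation Hoveyda–Grubbs catalyst RuCl2(H2IMes)(=CH-C6H4-2-OiPr) (10 mol%; H2IMes = 1,3-dimesityl-4,5-dihydroimidazol-2-ylidene), CH2Cl2, 40 °C
Reagents that add atoms: none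
Why: Olefin cross-metathesis between a terminal allyl group and a slowly homodimerising free tertiary allylic alcohol should give the (E)-disubstituted alkene selectively, the phosphine-free ruthenium carbene tolerates the peroxide and the free acid, and the tetrasubstituted ring alkene does not react.

**Compound list**
1 | 6-methylhept-5-en-2-one | CC(=O)CCC=C(C)C | starting material
2 | trimethylsulfoxonium chloride | C[S+](C)(C)=O.[Cl-] | starting material
3 | dimethylsulfoxonium methylide | C[S+](C)(=O)[CH2-] | intermediate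
4 | (2R)-2-methyl-2-(4-methylpent-3-en-1-yl)oxirane | C[C@]1(CO1)CCC=C(C)C | intermediate
5 | (2R)-2-methyl-2-(4-methylpent-3-en-1-yl)oxetane | C[C@]1(CCO1)CCC=C(C)C | intermediate
6 | (2E)-2-methyl-5-[(2R)-2-methyloxetan-2-yl]pent-2-enal | C[C@]1(CCO1)CC/C=C(\C)C=O | intermediate
7 | (2E)-2-methyl-5-[(2R)-2-methyloxetan-2-yl]pent-2-en-1-ol | C[C@]1(CCO1)CC/C=C(\C)CO | intermediate
8 | tert-butyl(dimethyl){[(2E)-2-methyl-5-[(2R)-2-methyloxetan-2-yl]pent-2-en-1-yl]oxy}silane | C[C@]1(CCO1)CC/C=C(\C)CO[Si](C)(C)C(C)(C)C | intermediate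
9 | [(2R,3R)-1-{[tert-butyl(dimethyl)silyl]oxy}-2-methyl-5-[(2R)-2-methyloxetan-2-yl]pentan-3-yl](isopinocampheyl)borane (boron on C3, syn to the new Cα–H; Ipc from (−)-α-pinene) | C[C@]1(CCO1)CC[C@@H]([BH][C@H]2C[C@H]3C[C@@H]([C@@H]2C)C3(C)C)[C@@H](C)CO[Si](C)(C)C(C)(C)C | intermediate
10 | (2S,3R)-1-{[tert-butyl(dimethyl)silyl]oxy}-2-methyl-5-[(2R)-2-methyloxetan-2-yl]pentan-3-ol | C[C@]1(CCO1)CC[C@@H](O)[C@@H](C)CO[Si](C)(C)C(C)(C)C | intermediate
11 | (2S,3R)-1-{[tert-butyl(dimethyl)silyl]oxy}-2-methyl-5-[(2R)-2-methyloxetan-2-yl]pentan-3-yl 4-nitrobenzenesulfonate | C[C@]1(CCO1)CC[C@@H](OS(=O)(=O)c2ccc(cc2)[N+](=O)[O-])[C@@H](C)CO[Si](C)(C)C(C)(C)C | intermediate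
12 | tert-butyl({(2S,3S)-3-hydroperoxy-2-methyl-5-[(2R)-2-methyloxetan-2-yl]pentyl}oxy)dimethylsilane | C[C@]1(CCO1)CC[C@H](OO)[C@@H](C)CO[Si](C)(C)C(C)(C)C | intermediate
13 | 2-[(3S,6S)-6-[(2S)-1-{[tert-butyl(dimethyl)silyl]oxy}propan-2-yl]-3-methyl-1,2-dioxan-3-yl]ethan-1-ol | OCC[C@]1(C)CC[C@@H]([C@@H](C)CO[Si](C)(C)C(C)(C)C)OO1 | intermediate
14 | [(3S,6S)-6-[(2S)-1-{[tert-butyl(dimethyl)silyl]oxy}propan-2-yl]-3-methyl-1,2-dioxan-3-yl]acetaldehyde | O=CC[C@]1(C)CC[C@@H]([C@@H](C)CO[Si](C)(C)C(C)(C)C)OO1 | intermediate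
15 | tert-butyl(dimethyl){(2S)-2-[(3S,6S)-6-methyl-6-(prop-2-en-1-yl)-1,2-dioxan-3-yl]propoxy}silane | C=CC[C@]1(C)CC[C@@H]([C@@H](C)CO[Si](C)(C)C(C)(C)C)OO1 | intermediate
16 | (2S)-2-[(3S,6S)-6-methyl-6-(prop-2-en-1-yl)-1,2-dioxan-3-yl]propan-1-ol | C=CC[C@]1(C)CC[C@@H]([C@@H](C)CO)OO1 | intermediate
17 | (2R)-2-[(3S,6S)-6-methyl-6-(prop-2-en-1-yl)-1,2-dioxan-3-yl]propanal | C=CC[C@]1(C)CC[C@@H]([C@@H](C)C=O)OO1 | intermediate
18 | (2R)-2-[(3S,6S)-6-methyl-6-(prop-2-en-1-yl)-1,2-dioxan-3-yl]propanoic acid | C=CC[C@]1(C)CC[C@@H]([C@@H](C)C(=O)O)OO1 | intermediate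
19 | dihydro-β-ionone, 4-(2,6,6-trimethylcyclohex-1-en-1-yl)butan-2-one | CC1=C(CCC(C)=O)C(C)(C)CCC1 | starting material
20 | ethyl (2E)-3-methyl-5-(2,6,6-trimethylcyclohex-1-en-1-yl)pent-2-enoate | CCOC(=O)/C=C(\C)CCC1=C(C)CCCC1(C)C | intermediate
21 | (2E)-3-methyl-5-(2,6,6-trimethylcyclohex-1-en-1-yl)pent-2-en-1-ol | OC/C=C(\C)CCC1=C(C)CCCC1(C)C | intermediate
22 | [(2S,3S)-3-methyl-3-[2-(2,6,6-trimethylcyclohex-1-en-1-yl)ethyl]oxiran-2-yl]methanol | CC1=C(CC[C@]2(C)O[C@H]2CO)C(C)(C)CCC1 | intermediate
23 | (2R,3S)-2-(iodomethyl)-3-methyl-3-[2-(2,6,6-trimethylcyclohex-1-en-1-yl)ethyl]oxirane | CC1=C(CC[C@]2(C)O[C@H]2CI)C(C)(C)CCC1 | intermediate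
24 | (3S)-3-methyl-5-(2,6,6-trimethylcyclohex-1-en-1-yl)pent-1-en-3-ol | CC1=C(CC[C@](C)(O)C=C)C(C)(C)CCC1 | intermediate
25 | (2R)-2-[(3S,6S)-6-[(2E,4S)-4-hydroxy-4-methyl-6-(2,6,6-trimethylcyclohex-1-en-1-yl)hex-2-en-1-yl]-6-methyl-1,2-dioxan-3-yl]propanoic acid | CC1=C(CC[C@](C)(O)/C=C/C[C@]2(C)CC[C@@H]([C@@H](C)C(=O)O)OO2)C(C)(C)CCC1 | target

**Step count**
Total: 17 steps. Longest linear sequence: 12 steps (steps 1–11, then step 17); the side chain takes steps 12–16.

**Steps most likely to fail**

Step 6. Bimolecular substitution at the β-branched secondary carbon is slow, so elimination, internal displacement of the sulfonate by the oxetane oxygen, and a second alkylation of the product hydroperoxide may compete. The fallback sets out from 11 and comes back at 12, and uses a masked, weakly basic peroxide nucleophile in a dipolar aprotic solvent. Compound 11 would be alkylated with the anion of 2-methoxypropan-2-yl hydroperoxide (CsOH, DMF, 0 °C), with inversion at C3, to give the mixed peroxyketal tert-butyl{[(2S,3S)-3-[(2-methoxypropan-2-yl)peroxy]-2-methyl-5-[(2R)-2-methyloxetan-2-yl]pentyl]oxy}dimethylsilane F1. Brief treatment with AcOH/H2O/THF would then unmask hydroperoxide 12.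

Step 7. The activated oxetane may ionise to a free tertiary cation, with loss of stereospecificity at C6 and elimination, or the Lewis acid may fragment the secondary hydroperoxide. The fallback sets out from 11 and comes back at 13, with the order of the two ring C–O bond formations exchanged. Perhydrolysis of the oxetane of 11 with ethereal H2O2 and catalytic TMSOTf (Et2O, −78 → 0 °C) should open C6 with inversion to the tertiary hydroperoxide (2S,3R,6S)-1-{[tert-butyl(dimethyl)silyl]oxy}-6-hydroperoxy-8-hydroxy-2,6-dimethyloctan-3-yl 4-nitrobenzenesulfonate F2. KOtBu with 18-crown-6 (THF, 0 °C) would then close the ring by intramolecular 6-exo-tet displacement of the C3 nosylate with inversion, giving 13.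

Step 4. The isopinocampheyl group may discriminate the faces of an acyclic trisubstituted alkene poorly, giving a mixture of diastereomers that is hard to separate before the ring is closed. The fallback sets out from 5 and comes back at 10, and builds the anti C3/Cα pair by carbonyl addition instead.
- Ozonolysis of 5 (O3, CH2Cl2, −78 °C; Me2S) would give 3-[(2R)-2-methyloxetan-2-yl]propanal F3.
- Crotylboration with the antipode of (E)-crotyldiisopinocampheylborane that delivers the (3R,4S) isomer (closed six-membered transition state, anti from the E-crotyl geometry) would give (3R,4S)-4-methyl-1-[(2R)-2-methyloxetan-2-yl]hex-5-en-3-ol F4.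
- Ozonolysis of the vinyl group with NaBH4 work-up would give (2S,3R)-2-methyl-5-[(2R)-2-methyloxetan-2-yl]pentane-1,3-diol F5.
- Selective silylation of the primary hydroxyl (TBSCl, imidazole, CH2Cl2, 0 °C) would give 10.

**Further compounds**
F1 | step 6 | tert-butyl{[(2S,3S)-3-[(2-methoxypropan-2-yl)peroxy]-2-methyl-5-[(2R)-2-methyloxetan-2-yl]pentyl]oxy}dimethylsilane | C[C@]1(CCO1)CC[C@H](OOC(C)(C)OC)[C@@H](C)CO[Si](C)(C)C(C)(C)C
F2 | step 7 | (2S,3R,6S)-1-{[tert-butyl(dimethyl)silyl]oxy}-6-hydroperoxy-8-hydroxy-2,6-dimethyloctan-3-yl 4-nitrobenzenesulfonate | C[C@@](OO)(CCO)CC[C@@H](OS(=O)(=O)c1ccc(cc1)[N+](=O)[O-])[C@@H](C)CO[Si](C)(C)C(C)(C)C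
F3 | step 4 | 3-[(2R)-2-methyloxetan-2-yl]propanal | C[C@]1(CCO1)CCC=O
F4 | step 4 | (3R,4S)-4-methyl-1-[(2R)-2-methyloxetan-2-yl]hex-5-en-3-ol | C[C@]1(CCO1)CC[C@@H](O)[C@@H](C)C=C
F5 | step 4 | (2S,3R)-2-methyl-5-[(2R)-2-methyloxetan-2-yl]pentane-1,3-diol | C[C@]1(CCO1)CC[C@@H](O)[C@@H](C)CO
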